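**Plan**

- Retrosynthesis first cuts the ring A O–ring D C bond of the 18-membered ring, with ring D replaced by a non-aromatic six-membered stand-in. It then cuts the stand-in ring (malonate C–C bonds), the ring C side chain (two olefination C=C bonds), the ring B–O–ring C ether (SNAr) and the ring A–ring B ethylene bridge (Wittig C=C).
- Enabling feature: ring D carries the ether oxygen and the bridge CH2 on C1 and C3 (meta). This is the oxygen/alkyl pattern of a 5-alkylcyclohexane-1,3-dione, whose 3-chloro-2-enone takes up the ortho-alkylated ring A phenoxide at C3 much more readily than an unactivated aryl halide would.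
- Forward order: ring A and ring B are joined (Wittig), ring C is added (SNAr), the ring C aldehyde is extended to a methyl enone, and the ring D stand-in is built by Michael–Claisen (first new ring). The 18-membered ring is then closed by phenoxide addition–elimination (second ring), the stand-in is aromatised and its extra oxygen removed through the triflate.
- Stereochemistry: the target has no stereocentre. C5 of the stand-in ring is the only one on the way; it is carried racemic and erased on aromatisation. Alkene geometries disappear on hydrogenation.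

Key step: step 12

Remark: all compounds containing C5 of the stand-in ring are racemic and their SMILES show one enantiomer. The two phenols of the target are carried as methyl ethers, and the ring A phenol that becomes the ether oxygen is carried as an isopropyl ether.

**Step 1**
Reactants: 1 2-hydroxy-5-methoxybenzaldehyde
Product: 2 5-methoxy-2-(propan-2-yloxy)benzaldehyde
Conditions: 2-bromopropane, K2CO3, DMF, 60 °C
Reagents that add atoms: 2-bromopropane, CC(C)Br
Why: Williamson ether synthesis on the only phenol present should install an isopropyl ether that withstands every later base, hydride, hydrogenation and aqueous acid step.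

**Step 2**
Reactants: 3 5-(hydroxymethyl)-2-methoxyphenol (isovanillyl alcohol)
Product: 4 [(3-hydroxy-4-methoxyphenyl)methyl]triphenylphosphonium bromide
Conditions: PPh3·HBr, MeCN, reflux
Reagents that add atoms: triphenylphosphine hydrobromide, Br.c1ccc(cc1)P(c1ccccc1)c1ccccc1
Why: The benzylic alcohol, activated by the para-methoxy group, should ionise under the mild acid and be captured by PPh3 (direct phosphonium salt formation from a benzylic alcohol), leaving the phenol untouched.

**Step 3**
Reactants: 4 [(3-hydroxy-4-methoxyphenyl)methyl]triphenylphosphonium bromide; 2 5-methoxy-2-(propan-2-yloxy)benzaldehyde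
Product: 6 2-methoxy-5-{2-[5-methoxy-2-(propan-2-yloxy)phenyl]ethenyl}phenol (E/Z mixture), via phosphorus ylide 5 (not isolated)
Conditions: KOtBu (2.2 equiv), THF, 0 °C → rt; 1 M HCl work-up
Reagents that add atoms: none
Why: Wittig olefination with two equivalents of base should work because the phenolate is meta to the ylide carbon and does not quench it, and the E/Z ratio is irrelevant since the alkene is saturated in step 6.

**Step 4**
Reactants: 6 2-methoxy-5-{2-[5-methoxy-2-(propan-2-yloxy)phenyl]ethenyl}phenol; 7 4-fluorobenzaldehyde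
Product: 8 4-(2-methoxy-5-{2-[5-methoxy-2-(propan-2-yloxy)phenyl]ethenyl}phenoxy)benzaldehyde
Conditions: K2CO3, DMF, 120 °C
Reagents that add atoms: none
Why: Nucleophilic aromatic substitution of the fluoride activated by the para-formyl group with a guaiacol-type phenoxide is the standard way to this kind of diaryl ether.

**Step 5**
Reactants: 8 4-(2-methoxy-5-{2-[5-methoxy-2-(propan-2-yloxy)phenyl]ethenyl}phenoxy)benzaldehyde
Product: 9 ethyl (2E)-3-[4-(2-methoxy-5-{2-[5-methoxy-2-(propan-2-yloxy)phenyl]ethenyl}phenoxy)phenyl]prop-2-enoate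
Conditions: triethyl phosphonoacetate, NaH, THF, 0 °C → rt
Reagents that add atoms: triethyl phosphonoacetate, CCOC(=O)CP(=O)(OCC)OCC
Why: Horner–Wadsworth–Emmons olefination of an aryl aldehyde should give the E-cinnamate and adds the two carbons that become the second bridge CH2 and C5 of the stand-in ring.

**Step 6**
Reactants: 9 ethyl (2E)-3-[4-(2-methoxy-5-{2-[5-methoxy-2-(propan-2-yloxy)phenyl]ethenyl}phenoxy)phenyl]prop-2-enoate
Product: 10 ethyl 3-[4-(2-methoxy-5-{2-[5-methoxy-2-(propan-2-yloxy)phenyl]ethyl}phenoxy)phenyl]propanoate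
Conditions: H2 (1 atm), 10% Pd/C, EtOAc, rt
Reagents that add atoms: none
Why: Catalytic hydrogenation should saturate the stilbene and the cinnamate double bonds in one operation, since no benzyl ether or halide is present and the alkyl aryl and diaryl ethers are inert.

**Step 7**
Reactants: 10 ethyl 3-[4-(2-methoxy-5-{2-[5-methoxy-2-(propan-2-yloxy)phenyl]ethyl}phenoxy)phenyl]propanoate
Product: 11 3-[4-(2-methoxy-5-{2-[5-methoxy-2-(propan-2-yloxy)phenyl]ethyl}phenoxy)phenyl]propanal
Conditions: i-Bu2AlH (1.1 equiv), CH2Cl2, −78 °C; MeOH, then aq. potassium sodium tartrate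
Reagents that add atoms: none
Why: Partial reduction of the ester at −78 °C should stop at the aluminium hemiacetal, which collapses to the aldehyde only on work-up.

**Step 8**
Reactants: 11 3-[4-(2-methoxy-5-{2-[5-methoxy-2-(propan-2-yloxy)phenyl]ethyl}phenoxy)phenyl]propanal
Product: 12 (3E)-6-[4-(2-methoxy-5-{2-[5-methoxy-2-(propan-2-yloxy)phenyl]ethyl}phenoxy)phenyl]hex-3-en-2-one
Conditions: Ph3P=CHC(O)CH3, toluene, 80 °C
Reagents that add atoms: 1-(triphenyl-λ5-phosphanylidene)propan-2-one, CC(=O)C=P(c1ccccc1)(c1ccccc1)c1ccccc1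
Why: Wittig olefination of an aliphatic aldehyde with the stabilised acetonylidene ylide should give the E-methyl enone without base-induced aldol side reactions.

**Step 9**
Reactants: 12 (3E)-6-[4-(2-methoxy-5-{2-[5-methoxy-2-(propan-2-yloxy)phenyl]ethyl}phenoxy)phenyl]hex-3-en-2-one; 13 diethyl malonate
Product: 17 5-{2-[4-(2-methoxy-5-{2-[5-methoxy-2-(propan-2-yloxy)phenyl]ethyl}phenoxy)phenyl]ethyl}cyclohexane-1,3-dione, via Michael adduct 14 (not isolated), via cyclic keto ester 15 (not isolated), via dioxo acid 16 (not isolated)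
Conditions: NaOEt, EtOH, reflux; aq. NaOH, reflux; aq. HCl to pH 1, 80 °C
Reagents that add atoms: none
Why: Michael addition of malonate to the enone, Claisen ring closure of the methyl ketone enolate onto an ester, saponification and decarboxylation form the classical route to 5-alkylcyclohexane-1,3-diones, and the stereocentres of the intermediates vanish in the symmetric dione.

**Step 10**
Reactants: 17 5-{2-[4-(2-methoxy-5-{2-[5-methoxy-2-(propan-2-yloxy)phenyl]ethyl}phenoxy)phenyl]ethyl}cyclohexane-1,3-dione
Product: 19 racemic 3-chloro-5-{2-[4-(2-methoxy-5-{2-[5-methoxy-2-(propan-2-yloxy)phenyl]ethyl}phenoxy)phenyl]ethyl}cyclohex-2-en-1-one, via enol chlorooxalate 18 (not isolated)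
Conditions: (COCl)2 (1.5 equiv), CHCl3, 0 °C → reflux
Reagents that add atoms: oxalyl chloride, ClC(=O)C(=O)Cl
Why: O-acylation of the enolised dione by oxalyl chloride, then chloride addition–elimination with loss of CO and CO2, is the standard conversion of a 1,3-dione into its β-chloroenone; C5 becomes a stereocentre without control, so the product is racemic.

**Step 11**
Reactants: 19 racemic 3-chloro-5-{2-[4-(2-methoxy-5-{2-[5-methoxy-2-(propan-2-yloxy)phenyl]ethyl}phenoxy)phenyl]ethyl}cyclohex-2-en-1-one
Product: 20 racemic 3-chloro-5-[2-(4-{5-[2-(2-hydroxy-5-methoxyphenyl)ethyl]-2-methoxyphenoxy}phenyl)ethyl]cyclohex-2-en-1-one (seco phenol chloroenone)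
Conditions: BCl3 (3 equiv), CH2Cl2, −78 → 0 °C; ice-water
Reagents that add atoms: none
Why: BCl3 dealkylation cleaves a secondary alkyl aryl ether much faster than methyl aryl ethers, and the chloroenone should survive because chloride is the only nucleophile present and its addition–elimination is degenerate.

**Step 12**
Reactants: 20 racemic 3-chloro-5-[2-(4-{5-[2-(2-hydroxy-5-methoxyphenyl)ethyl]-2-methoxyphenoxy}phenyl)ethyl]cyclohex-2-en-1-one
Product: 21 racemic macrocyclic 3-aryloxycyclohex-2-en-1-one (ring A oxygen bonded to C3 of the enone in place of chloride, 18-membered ring)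
Conditions: Cs2CO3 (3 equiv), MeCN, 50 °C, slow addition of 20 (final 2 mM)
Reagents that add atoms: none
Why: Cs2CO3 converts the ring A phenol into its caesium phenoxide, which adds to C3 of the β-chloroenone to give a chloro-substituted enolate that expels chloride, i.e. addition–elimination at an sp2 carbon (vinylogous acyl substitution). The closest known reaction is the intermolecular formation of 3-aryloxycyclohex-2-enones from phenoxides and 3-chlorocyclohex-2-enone, which runs at or near room temperature even with ortho-substituted phenols. The 18-membered ring closes in the exo-trig mode (the attacked C2=C3 bond lies outside the new ring), followed by loss of chloride. No stereocentre is formed; C5 is untouched and stays racemic. The step needs O- rather than ortho-C-attack of the ambident phenoxide, which the large caesium counter-ion in a polar aprotic solvent and the hard vinylogous acid chloride should secure. It also needs ring closure rather than chain growth, which slow addition to high dilution and the two flexible ethylene bridges should secure.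

**Step 13**
Reactants: 21 racemic macrocyclic 3-aryloxycyclohex-2-en-1-one
Product: 23 macrocyclic phenol (dihydroptychantol A dimethyl ether with an extra OH on ring D), via silyl dienol ether 22 (not isolated)
Conditions: LiN(i-Pr)2, THF, −78 °C; Me3SiCl; then Pd(OAc)2 (1.1 equiv), MeCN, rt
Reagents that add atoms: none
Why: Kinetic deprotonation of the vinylogous ester at C6 and silylation give the cross-conjugated silyl dienol ether, and Saegusa–Ito oxidation (palladation at C6, β-hydride elimination from C5) gives a cyclohexa-2,5-dienone that tautomerises to the phenol and erases the C5 stereocentre.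

**Step 14**
Reactants: 23 macrocyclic phenol
Product: 24 macrocyclic aryl triflate (ring D OH of 23 as its trifluoromethanesulfonate)
Conditions: Tf2O, pyridine, CH2Cl2, 0 °C
Reagents that add atoms: trifluoromethanesulfonic anhydride, O=S(=O)(OS(=O)(=O)C(F)(F)F)C(F)(F)F
Why: O-sulfonylation of the only free phenol turns the surplus oxygen into a leaving group for palladium.

**Step 15**
Reactants: 24 macrocyclic aryl triflate
Product: 25 dihydroptychantol A dimethyl ether
Conditions: Pd(OAc)2 (5 mol %), 1,1'-bis(diphenylphosphino)ferrocene (10 mol %), HCO2H, Et3N, DMF, 80 °C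
Reagents that add atoms: none
Why: Palladium-catalysed reductive cleavage of an aryl triflate should work here: oxidative addition to zerovalent palladium, formate as hydride donor with loss of CO2, then reductive elimination; methyl and diaryl ethers are inert.

**Step 16**
Reactants: 25 dihydroptychantol A dimethyl ether
Product: 26 dihydroptychantol A
Conditions: BBr3 (6 equiv), CH2Cl2, −78 °C → rt; H2O
Reagents that add atoms: none
Why: BBr3 demethylation cleaves both aryl methyl ethers and leaves the two diaryl ether bonds intact, as is usual for this family of macrocycles.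

**Compound list**

1 | 2-hydroxy-5-methoxybenzaldehyde | COc1ccc(O)c(C=O)c1 | starting material
2 | 5-methoxy-2-(propan-2-yloxy)benzaldehyde | COc1ccc(OC(C)C)c(C=O)c1 | intermediate
3 | 5-(hydroxymethyl)-2-methoxyphenol (isovanillyl alcohol) | COc1ccc(CO)cc1O | starting material
4 | [(3-hydroxy-4-methoxyphenyl)methyl]triphenylphosphonium bromide | COc1ccc(C[P+](c2ccccc2)(c2ccccc2)c2ccccc2)cc1O.[Br-] | intermediate
5 | potassium 2-methoxy-5-[(triphenyl-λ5-phosphanylidene)methyl]phenolate (ylide) | COc1ccc(C=P(c2ccccc2)(c2ccccc2)c2ccccc2)cc1[O-].[K+] | intermediate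
6 | 2-methoxy-5-{2-[5-methoxy-2-(propan-2-yloxy)phenyl]ethenyl}phenol (E/Z mixture, geometry not fixed) | COc1ccc(C=Cc2cc(OC)ccc2OC(C)C)cc1O | intermediate
7 | 4-fluorobenzaldehyde | O=Cc1ccc(F)cc1 | starting material
8 | 4-(2-methoxy-5-{2-[5-methoxy-2-(propan-2-yloxy)phenyl]ethenyl}phenoxy)benzaldehyde (E/Z mixture at the stilbene) | COc1ccc(C=Cc2cc(OC)ccc2OC(C)C)cc1Oc1ccc(C=O)cc1 | intermediate
9 | ethyl (2E)-3-[4-(2-methoxy-5-{2-[5-methoxy-2-(propan-2-yloxy)phenyl]ethenyl}phenoxy)phenyl]prop-2-enoate (E/Z mixture at the stilbene) | CCOC(=O)/C=C/c1ccc(Oc2cc(C=Cc3cc(OC)ccc3OC(C)C)ccc2OC)cc1 | intermediate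
10 | ethyl 3-[4-(2-methoxy-5-{2-[5-methoxy-2-(propan-2-yloxy)phenyl]ethyl}phenoxy)phenyl]propanoate | CCOC(=O)CCc1ccc(Oc2cc(CCc3cc(OC)ccc3OC(C)C)ccc2OC)cc1 | intermediate
11 | 3-[4-(2-methoxy-5-{2-[5-methoxy-2-(propan-2-yloxy)phenyl]ethyl}phenoxy)phenyl]propanal | O=CCCc1ccc(Oc2cc(CCc3cc(OC)ccc3OC(C)C)ccc2OC)cc1 | intermediate
12 | (3E)-6-[4-(2-methoxy-5-{2-[5-methoxy-2-(propan-2-yloxy)phenyl]ethyl}phenoxy)phenyl]hex-3-en-2-one | CC(=O)/C=C/CCc1ccc(Oc2cc(CCc3cc(OC)ccc3OC(C)C)ccc2OC)cc1 | intermediate
13 | diethyl malonate | CCOC(=O)CC(=O)OCC | starting material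
14 | diethyl 2-{1-[4-(2-methoxy-5-{2-[5-methoxy-2-(propan-2-yloxy)phenyl]ethyl}phenoxy)phenyl]-5-oxohexan-3-yl}propanedioate (racemic, one enantiomer drawn) | CCOC(=O)C(C(=O)OCC)[C@H](CC(C)=O)CCc1ccc(Oc2cc(CCc3cc(OC)ccc3OC(C)C)ccc2OC)cc1 | intermediate
15 | ethyl 6-{2-[4-(2-methoxy-5-{2-[5-methoxy-2-(propan-2-yloxy)phenyl]ethyl}phenoxy)phenyl]ethyl}-2,4-dioxocyclohexane-1-carboxylate (racemic, trans isomer drawn, present as its sodium enolate) | CCOC(=O)[C@H]1C(=O)CC(=O)C[C@@H]1CCc1ccc(Oc2cc(CCc3cc(OC)ccc3OC(C)C)ccc2OC)cc1 | intermediate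
16 | 6-{2-[4-(2-methoxy-5-{2-[5-methoxy-2-(propan-2-yloxy)phenyl]ethyl}phenoxy)phenyl]ethyl}-2,4-dioxocyclohexane-1-carboxylic acid (racemic, trans isomer drawn) | OC(=O)[C@H]1C(=O)CC(=O)C[C@@H]1CCc1ccc(Oc2cc(CCc3cc(OC)ccc3OC(C)C)ccc2OC)cc1 | intermediate
17 | 5-{2-[4-(2-methoxy-5-{2-[5-methoxy-2-(propan-2-yloxy)phenyl]ethyl}phenoxy)phenyl]ethyl}cyclohexane-1,3-dione | O=C1CC(=O)CC(CCc2ccc(Oc3cc(CCc4cc(OC)ccc4OC(C)C)ccc3OC)cc2)C1 | intermediate
18 | 5-{2-[4-(2-methoxy-5-{2-[5-methoxy-2-(propan-2-yloxy)phenyl]ethyl}phenoxy)phenyl]ethyl}-3-oxocyclohex-1-en-1-yl chloro(oxo)acetate (racemic, one enantiomer drawn) | COc1ccc(OC(C)C)c(CCc2ccc(OC)c(Oc3ccc(CC[C@@H]4CC(=O)C=C(OC(=O)C(Cl)=O)C4)cc3)c2)c1 | intermediate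
19 | 3-chloro-5-{2-[4-(2-methoxy-5-{2-[5-methoxy-2-(propan-2-yloxy)phenyl]ethyl}phenoxy)phenyl]ethyl}cyclohex-2-en-1-one (racemic, one enantiomer drawn) | COc1ccc(OC(C)C)c(CCc2ccc(OC)c(Oc3ccc(CC[C@@H]4CC(=O)C=C(Cl)C4)cc3)c2)c1 | intermediate
20 | 3-chloro-5-[2-(4-{5-[2-(2-hydroxy-5-methoxyphenyl)ethyl]-2-methoxyphenoxy}phenyl)ethyl]cyclohex-2-en-1-one (seco phenol chloroenone; racemic, one enantiomer drawn) | COc1ccc(O)c(CCc2ccc(OC)c(Oc3ccc(CC[C@@H]4CC(=O)C=C(Cl)C4)cc3)c2)c1 | intermediate
21 | macrocyclic 3-aryloxycyclohex-2-en-1-one: 18-membered ring, ring A oxygen on C3 of the enone, bridge on C5, ring A and ring B methyl ethers (racemic, one enantiomer drawn) | COc1ccc2c(c1)CCc1ccc(OC)c(c1)Oc1ccc(cc1)CC[C@@H]1CC(=O)C=C(C1)O2 | intermediate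
22 | 1-(trimethylsilyloxy)cyclohexa-1,3-diene derived from 21 (C1=C6 and C2=C3 double bonds, aryloxy on C3; racemic, one enantiomer drawn) | COc1ccc2c(c1)CCc1ccc(OC)c(c1)Oc1ccc(cc1)CC[C@@H]1C=C(O[Si](C)(C)C)C=C(C1)O2 | intermediate
23 | dihydroptychantol A dimethyl ether bearing an extra OH on ring D, meta to both the ether oxygen and the bridge CH2 | COc1ccc2c(c1)CCc1ccc(OC)c(c1)Oc1ccc(cc1)CCc1cc(O)cc(c1)O2 | intermediate
24 | trifluoromethanesulfonate of the ring D phenol 23 | COc1ccc2c(c1)CCc1ccc(OC)c(c1)Oc1ccc(cc1)CCc1cc(OS(=O)(=O)C(F)(F)F)cc(c1)O2 | intermediate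
25 | dihydroptychantol A dimethyl ether (ring A OMe, ring B OMe) | COc1ccc2c(c1)CCc1ccc(OC)c(c1)Oc1ccc(cc1)CCc1cccc(c1)O2 | intermediate
26 | dihydroptychantol A | Oc1ccc2c(c1)CCc1ccc(O)c(c1)Oc1ccc(cc1)CCc1cccc(c1)O2 | target

**Step count**

Total: 16 steps. Longest linear sequence: 15 steps (from 1 through steps 1 and 3–16, or from 3 through steps 2–16).

**Steps most likely to fail**

1. Step 12 (macrocyclisation). Chain growth by intermolecular addition–elimination may outrun closure of the 18-membered ring, or the chloroenone may be consumed by deprotonation at its γ-carbon and self-condensation. Fallback: the same aryl–oxygen bond is closed on an aromatic ring D by palladium catalysis. It sets out from dione 17. Dehydrogenation over 10% Pd/C in refluxing mesitylene should give the 5-substituted resorcinol F1. Tf2O and pyridine should convert it into the bis(triflate) F2. BCl3 at −78 → 0 °C should remove the isopropyl group to give the phenol bis(triflate) F3. Pd(OAc)2, 2-(di-tert-butylphosphino)-2',4',6'-triisopropylbiphenyl and K3PO4 in toluene at 100 °C under high dilution should then join the ring A oxygen to either of the two equivalent triflate-bearing carbons. This comes back to the route at triflate 24 and bypasses steps 10–14.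

2. Step 11 (isopropyl ether cleavage beside the chloroenone). Lewis-acid activation of the chloroenone may lead to Friedel–Crafts-type attack on an electron-rich ring, or the vinylogous chloride may hydrolyse during the aqueous quench. Fallback: the order of the two operations is reversed. From dione 17, BCl3 should give the phenol dione F4, since the dione only forms a borate that returns on aqueous work-up. Oxalyl chloride (1.05 equiv, CH2Cl2, 0 °C, no base) should then chlorinate only the enolised dione. This rests on a vinylogous carboxylic acid being acylated far faster than a neutral, hindered phenol, as in the preparation of hydroxybenzoyl chlorides from hydroxybenzoic acids. The sequence comes back to the route at 20.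

3. Step 13 (aromatisation). Deprotonation may occur at the γ-carbon C4 instead of C6, or the silyl group may be lost before palladation; either returns the enone or gives mixtures. Fallback: an enolate-free oxidative dehydrogenation. From 21, catalytic I2 in DMSO at 80 °C (α-iodination, loss of HI, DMSO as terminal oxidant) should give phenol 23 directly, where it rejoins the route; no new compound arises (F0).

**Further compounds**

F1 | step 12 | 5-{2-[4-(2-methoxy-5-{2-[5-methoxy-2-(propan-2-yloxy)phenyl]ethyl}phenoxy)phenyl]ethyl}benzene-1,3-diol | COc1ccc(OC(C)C)c(CCc2ccc(OC)c(Oc3ccc(CCc4cc(O)cc(O)c4)cc3)c2)c1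
F2 | step 12 | 5-{2-[4-(2-methoxy-5-{2-[5-methoxy-2-(propan-2-yloxy)phenyl]ethyl}phenoxy)phenyl]ethyl}-1,3-phenylene bis(trifluoromethanesulfonate) | COc1ccc(OC(C)C)c(CCc2ccc(OC)c(Oc3ccc(CCc4cc(OS(=O)(=O)C(F)(F)F)cc(OS(=O)(=O)C(F)(F)F)c4)cc3)c2)c1
F3 | step 12 | 5-[2-(4-{5-[2-(2-hydroxy-5-methoxyphenyl)ethyl]-2-methoxyphenoxy}phenyl)ethyl]-1,3-phenylene bis(trifluoromethanesulfonate) | COc1ccc(O)c(CCc2ccc(OC)c(Oc3ccc(CCc4cc(OS(=O)(=O)C(F)(F)F)cc(OS(=O)(=O)C(F)(F)F)c4)cc3)c2)c1
F4 | step 11 | 5-[2-(4-{5-[2-(2-hydroxy-5-methoxyphenyl)ethyl]-2-methoxyphenoxy}phenyl)ethyl]cyclohexane-1,3-dione | COc1ccc(O)c(CCc2ccc(OC)c(Oc3ccc(CCC4CC(=O)CC(=O)C4)cc3)c2)c1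
F0 | step 13 | none | none
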